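**Assumption:** 3-(4-hydroxy-3-methoxyphenyl)propanoic acid (dihydroferulic acid) is bought; it is also one hydrogenation away from ferulic acid.

The target is taxiresinol 9-O-acetate: a 2-aryl-3-(acetoxymethyl)-4-benzyl-oxolane, (2S,3R,4R), with 2,3-trans and 3,4-cis substituents. Lignan numbering is used below: C7/C8/C9 for the catechol-side unit, C7′/C8′/C9′ for the guaiacyl-side unit.

## Retrosynthetic overview

1. Target 11 ⇐ taxiresinol 10, by enzymatic acetylation of its only aliphatic OH.
2. 10 ⇐ C2-symmetric (−)-secoisolariciresinol 7. One guaiacyl ring is oxidatively demethylated to an o-quinone, which tautomerises to the p-quinone methide and is captured at C7 by the 9′-OH. This is the only ring-forming step (oxolane ring; sets C7). It is the quinone-methide/γ-hydroxyl closure of lignan biosynthesis, run in the oxidative direction, so the demethylated ring is automatically the C7 aryl ring.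
3. 7 ⇐ (R,R)-bis-imide 6, by global hydride reduction (auxiliaries and pivalates removed together).
4. 6 ⇐ two molecules of imide 4, by auxiliary-controlled oxidative 8–8′ radical homocoupling of the enolate (sets C8 and C8′).
5. 4 ⇐ dihydroferulic acid 1 + (S)-4-isopropyl-oxazolidinone 2.

## Route

**Step 1**
Reactants: 1 3-(4-hydroxy-3-methoxyphenyl)propanoic acid; 2 (S)-4-isopropyl-1,3-oxazolidin-2-one
Product: 4 (4S)-4-isopropyl-3-[3-(3-methoxy-4-pivaloyloxyphenyl)propanoyl]-1,3-oxazolidin-2-one, via mixed pivalic anhydride 3 (not isolated)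
Conditions: PivCl (2.1 equiv), Et3N (3.5 equiv), THF, −20 → 0 °C; then LiCl (1.1 equiv), 2 (1.0 equiv), rt
Reagents that add atoms: pivaloyl chloride, CC(C)(C)C(Cl)=O
Why: PivCl/Et3N turns the phenol into its pivalate (no α-hydrogens, so it tolerates the later enolate step) and the acid into the mixed pivalic anhydride in one pot, and the LiCl-activated oxazolidinone then attacks the less hindered acyl carbon (mixed-anhydride N-acylation); no new stereocentre.

**Step 2**
Reactants: 4 (4S)-4-isopropyl-3-[3-(3-methoxy-4-pivaloyloxyphenyl)propanoyl]-1,3-oxazolidin-2-one (two molecules)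
Product: 6 (2R,3R)-2,3-bis(3-methoxy-4-pivaloyloxybenzyl)-1,4-bis[(4S)-4-isopropyl-2-oxo-1,3-oxazolidin-3-yl]butane-1,4-dione, via lithium Z-enolate 5 (not isolated)
Conditions: LDA (1.05 equiv), THF, −78 °C; then TiCl4 (1.1 equiv, in CH2Cl2), −78 °C → rt; major diastereomer isolated by crystallisation
Reagents that add atoms: none
Why: Oxidative homocoupling of a chiral imide enolate: the chelated Z-enolate is transmetalated to a tetravalent titanium enolate, which gives up one electron to the metal (leaving trivalent titanium), and the resulting α-acyl radicals join C8–C8′ on the face opposite the isopropyl group at both centres, so the (S)-auxiliary gives the (R,R)-dimer as the major isomer.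

**Step 3**
Reactants: 6 (2R,3R)-2,3-bis(3-methoxy-4-pivaloyloxybenzyl)-1,4-bis[(4S)-4-isopropyl-2-oxo-1,3-oxazolidin-3-yl]butane-1,4-dione
Product: 7 (−)-secoisolariciresinol (2R,3R)-2,3-bis(4-hydroxy-3-methoxybenzyl)butane-1,4-diol
Conditions: LiAlH4 (5 equiv), THF, 0 °C → rt; then H2O and dilute HCl to pH 5
Reagents that add atoms: none
Why: Hydride reduction converts both exocyclic imide carbonyls into primary alcohols with release of the auxiliary and cleaves both aryl pivalates in the same pot; reduction is faster than enolisation, so C8 and C8′ keep their configuration.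

**Step 4**
Reactants: 7 (−)-secoisolariciresinol (2R,3R)-2,3-bis(4-hydroxy-3-methoxybenzyl)butane-1,4-diol
Product: 10 taxiresinol 4-[(2S,3R,4R)-4-(4-hydroxy-3-methoxybenzyl)-3-(hydroxymethyl)oxolan-2-yl]benzene-1,2-diol, via o-quinone 8 (not isolated), via p-quinone methide 9 (not isolated)
Conditions: NaIO4 (0.8 equiv), THF/H2O (1:1), 0 °C, 10 min; cold EtOAc extraction; then Et3N (0.3 equiv), EtOAc, 0 °C → rt, Ar; AcOH quench (unreacted 7 recovered and recycled)
Reagents that add atoms: water, O
Why: Proposed new method: periodate oxidises a 2-methoxyphenol to the o-quinone with loss of methanol (ipso attack of water at the methoxy-bearing carbon of the aryloxy-periodate intermediate, i.e. Adler-type oxidative demethylation of guaiacols), and because 7 is C2-symmetric either ring gives the same mono-o-quinone 8, so the demethylated ring is necessarily the one that becomes the C7 aryl group; amine-catalysed vinylogous enolisation of 8 (loss of a C7 hydrogen) gives the 2-hydroxy-p-quinone methide 9, whose C7 is captured 5-exo by the 9′-OH (the 9-OH could only give an oxetane), the aryl group ending trans to the C8 hydroxymethyl group (7S) because the all-cis alternative is strained and the oxa-Michael addition is reversible through the free para-phenol; the closest known reactions are the o-quinone to p-quinone methide tautomerisation with intramolecular O-capture (carnosic acid to carnosol) and the quinone-methide/γ-hydroxyl ring closure of lignan biosynthesis.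

**Step 5**
Reactants: 10 taxiresinol 4-[(2S,3R,4R)-4-(4-hydroxy-3-methoxybenzyl)-3-(hydroxymethyl)oxolan-2-yl]benzene-1,2-diol
Product: 11 [(2S,3R,4R)-2-(3,4-dihydroxyphenyl)-4-(4-hydroxy-3-methoxybenzyl)oxolan-3-yl]methyl acetate
Conditions: Novozym 435 (immobilised Candida antarctica lipase B), vinyl acetate (5 equiv), THF, 40 °C, Ar
Reagents that add atoms: vinyl acetate, CC(=O)OC=C
Why: Lipase-catalysed transesterification acylates the primary aliphatic hydroxyl and leaves the three phenols alone, is made irreversible by tautomerisation of vinyl alcohol to acetaldehyde, and is neutral, so the acid-labile benzylic ether and all three stereocentres are untouched.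

## Compound list

1 | 3-(4-hydroxy-3-methoxyphenyl)propanoic acid (dihydroferulic acid) | COc1cc(CCC(=O)O)ccc1O | starting material
2 | (S)-4-isopropyl-1,3-oxazolidin-2-one | CC(C)[C@H]1COC(=O)N1 | starting material
3 | 3-(3-methoxy-4-pivaloyloxyphenyl)propanoic pivalic anhydride | COc1cc(CCC(=O)OC(=O)C(C)(C)C)ccc1OC(=O)C(C)(C)C | intermediate
4 | (4S)-4-isopropyl-3-[3-(3-methoxy-4-pivaloyloxyphenyl)propanoyl]-1,3-oxazolidin-2-one | CC(C)[C@H]1COC(=O)N1C(=O)CCc1ccc(OC(=O)C(C)(C)C)c(OC)c1 | intermediate
5 | lithium (Z)-enolate of 4 | CC(C)[C@H]1COC(=O)N1/C([O-])=C/Cc1ccc(OC(=O)C(C)(C)C)c(OC)c1.[Li+] | intermediate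
6 | (2R,3R)-2,3-bis(3-methoxy-4-pivaloyloxybenzyl)-1,4-bis[(4S)-4-isopropyl-2-oxo-1,3-oxazolidin-3-yl]butane-1,4-dione | CC(C)[C@H]1COC(=O)N1C(=O)[C@H](Cc1ccc(OC(=O)C(C)(C)C)c(OC)c1)[C@@H](Cc1ccc(OC(=O)C(C)(C)C)c(OC)c1)C(=O)N1C(=O)OC[C@@H]1C(C)C | intermediate
7 | (−)-secoisolariciresinol = (2R,3R)-2,3-bis(4-hydroxy-3-methoxybenzyl)butane-1,4-diol | OC[C@H](Cc1ccc(O)c(OC)c1)[C@H](CO)Cc1ccc(O)c(OC)c1 | intermediate
8 | 4-[(2R,3R)-4-hydroxy-3-(4-hydroxy-3-methoxybenzyl)-2-(hydroxymethyl)butyl]cyclohexa-3,5-diene-1,2-dione (o-quinone) | OC[C@H](CC1=CC(=O)C(=O)C=C1)[C@H](CO)Cc1ccc(O)c(OC)c1 | intermediate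
9 | 2-hydroxy-4-[(2R,3R)-4-hydroxy-3-(4-hydroxy-3-methoxybenzyl)-2-(hydroxymethyl)butylidene]cyclohexa-2,5-dien-1-one (p-quinone methide) | OC[C@H](C=C1C=CC(=O)C(O)=C1)[C@H](CO)Cc1ccc(O)c(OC)c1 | intermediate
10 | taxiresinol = 4-[(2S,3R,4R)-4-(4-hydroxy-3-methoxybenzyl)-3-(hydroxymethyl)oxolan-2-yl]benzene-1,2-diol | COc1cc(C[C@H]2CO[C@H](c3ccc(O)c(O)c3)[C@H]2CO)ccc1O | intermediate
11 | [(2S,3R,4R)-2-(3,4-dihydroxyphenyl)-4-(4-hydroxy-3-methoxybenzyl)oxolan-3-yl]methyl acetate | COc1cc(C[C@H]2CO[C@H](c3ccc(O)c(O)c3)[C@H]2COC(C)=O)ccc1O | target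

## Step count and risks

Total: 5 steps. Longest linear sequence: 5 steps (1 → 4 → 6 → 7 → 10 → 11).

**Most likely to fail: step 4.** The cascade is untested. The o-quinone to quinone methide tautomerisation of a simple alkyl o-quinone may be slow. The catechol product is more easily oxidised than the starting guaiacol, which is why the oxidant is removed before the base is added. Mono-oxidation of a symmetric substrate is statistical, so I expect roughly 30% per pass with recovery of 7.

The fallback sets out from 7 and comes back at 10. It masks one phenol first, so that ring closure and demethylation become two separately precedented operations on the single free-phenol ring. Schotten–Baumann mono-pivaloylation (PivCl 1.0 equiv, aq. NaOH/CH2Cl2, 0 °C; the two phenols are equivalent, diester and 7 are recycled) gives 4-O-pivaloyl-secoisolariciresinol F1. DDQ (1.05 equiv, 1,4-dioxane, rt) dehydrogenates only the free-phenol ring to its p-quinone methide, which closes onto the 9′-OH to give (+)-lariciresinol 4′-O-pivalate F2. IBX (1.2 equiv, DMF, −25 → 0 °C) followed by aq. Na2S2O4 demethylates the only free guaiacol, which is the C7 aryl ring, to give taxiresinol 4′-O-pivalate F3. K2CO3, MeOH, rt under argon removes the pivalate and returns 10.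

**Second: step 2.** The coupling has close precedent, but the diastereomer ratio is usually not perfect and the aryl pivalate is an untested passenger.

The fallback sets out from 4 and comes back at 7. It builds the 8–8′ bond by two ionic alkylations through the classical β-benzyl-butyrolactone. The sodium enolate of 4 (NaN(SiMe3)2, THF, −78 °C) is alkylated with tert-butyl bromoacetate to give tert-butyl (3R)-4-[(4S)-4-isopropyl-2-oxo-1,3-oxazolidin-3-yl]-3-(3-methoxy-4-pivaloyloxybenzyl)-4-oxobutanoate F4. LiBH4, THF/H2O, 0 °C reduces only the imide to tert-butyl (3R)-4-hydroxy-3-(3-methoxy-4-pivaloyloxybenzyl)butanoate F5. TFA, CH2Cl2 closes (4R)-4-(3-methoxy-4-pivaloyloxybenzyl)oxolan-2-one F6. LiN(SiMe3)2, THF, −78 °C, then 4-benzyloxy-3-methoxybenzyl bromide, alkylates anti to the C4 substituent to give (3R,4R)-3-(4-benzyloxy-3-methoxybenzyl)-4-(3-methoxy-4-pivaloyloxybenzyl)oxolan-2-one F7. LiAlH4, THF reduces the lactone and cleaves the pivalate to (2R,3R)-2-(4-benzyloxy-3-methoxybenzyl)-3-(4-hydroxy-3-methoxybenzyl)butane-1,4-diol F8. H2, Pd/C, EtOAc removes the benzyl ether and returns 7.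

**Third: step 5.** The lipase may be slow on this bulky, air-sensitive triphenol.

The fallback sets out from 10 and comes back at 11. Ac2O, pyridine, rt gives taxiresinol tetraacetate F9. Pyrrolidine (3.3 equiv), CH2Cl2, 0 °C under argon then cleaves the three aryl acetates by aminolysis and leaves the alkyl acetate, returning 11.

## Further compounds

F1 | step 4 | 4-O-pivaloyl-secoisolariciresinol = 4-[(2R,3R)-4-hydroxy-3-(4-hydroxy-3-methoxybenzyl)-2-(hydroxymethyl)butyl]-2-methoxyphenyl pivalate | OC[C@H](Cc1ccc(O)c(OC)c1)[C@H](CO)Cc1ccc(OC(=O)C(C)(C)C)c(OC)c1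
F2 | step 4 | (+)-lariciresinol 4′-O-pivalate = 4-{[(3R,4R,5S)-5-(4-hydroxy-3-methoxyphenyl)-4-(hydroxymethyl)oxolan-3-yl]methyl}-2-methoxyphenyl pivalate | COc1cc(C[C@H]2CO[C@H](c3ccc(O)c(OC)c3)[C@H]2CO)ccc1OC(=O)C(C)(C)C
F3 | step 4 | taxiresinol 4′-O-pivalate = 4-{[(3R,4R,5S)-5-(3,4-dihydroxyphenyl)-4-(hydroxymethyl)oxolan-3-yl]methyl}-2-methoxyphenyl pivalate | COc1cc(C[C@H]2CO[C@H](c3ccc(O)c(O)c3)[C@H]2CO)ccc1OC(=O)C(C)(C)C
F4 | step 2 | tert-butyl (3R)-4-[(4S)-4-isopropyl-2-oxo-1,3-oxazolidin-3-yl]-3-(3-methoxy-4-pivaloyloxybenzyl)-4-oxobutanoate | CC(C)[C@H]1COC(=O)N1C(=O)[C@H](Cc1ccc(OC(=O)C(C)(C)C)c(OC)c1)CC(=O)OC(C)(C)C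
F5 | step 2 | tert-butyl (3R)-4-hydroxy-3-(3-methoxy-4-pivaloyloxybenzyl)butanoate | OC[C@H](Cc1ccc(OC(=O)C(C)(C)C)c(OC)c1)CC(=O)OC(C)(C)C
F6 | step 2 | (4R)-4-(3-methoxy-4-pivaloyloxybenzyl)oxolan-2-one | O=C1C[C@@H](Cc2ccc(OC(=O)C(C)(C)C)c(OC)c2)CO1
F7 | step 2 | (3R,4R)-3-(4-benzyloxy-3-methoxybenzyl)-4-(3-methoxy-4-pivaloyloxybenzyl)oxolan-2-one | COc1cc(C[C@H]2COC(=O)[C@@H]2Cc2ccc(OCc3ccccc3)c(OC)c2)ccc1OC(=O)C(C)(C)C
F8 | step 2 | (2R,3R)-2-(4-benzyloxy-3-methoxybenzyl)-3-(4-hydroxy-3-methoxybenzyl)butane-1,4-diol | OC[C@H](Cc1ccc(OCc2ccccc2)c(OC)c1)[C@H](CO)Cc1ccc(O)c(OC)c1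
F9 | step 5 | taxiresinol tetraacetate = [(2S,3R,4R)-4-(4-acetoxy-3-methoxybenzyl)-2-(3,4-diacetoxyphenyl)oxolan-3-yl]methyl acetate | COc1cc(C[C@H]2CO[C@H](c3ccc(OC(C)=O)c(OC(C)=O)c3)[C@H]2COC(C)=O)ccc1OC(C)=O
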